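**Strategy.** The target is (+)-catechin bearing two identical (2R,3S,4S)-fisetinidol units on C-6 and C-8 of its phloroglucinol ring (ring D). The route exploits this: each fisetinidol pyran ring (O-1, C-2, C-3, C-4) maps onto a 2-hydroxychalcone, with C-4 as the β-carbon, C-2 as the carbonyl carbon and O-1 as the phenol oxygen. In the key step three components, tetra-O-benzylcatechin and two chalcone molecules, are joined in one operation: a chiral acid closes each chalcone to a flavylium ion (O-1–C-2 bond) and ring D adds to C-4 at C-8 and C-6, giving a bis(4H-chromene). Hydroboration then relays the C-4 configuration to C-3 and C-2.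

Key step: step 3

Assumption: the (R)-antipode of the chiral acid is written for Si-face addition; if the sense of induction proves opposite, the (S)-antipode is used in the same way.

**Step 1**
Reactants: 1 (+)-catechin
Product: 2 5,7,3',4'-tetra-O-benzyl-(+)-catechin
Conditions: BnBr (4.4 equiv), K2CO3, DMF, 0 °C to rt, argon
Reagents that add atoms: benzyl bromide, BrCc1ccccc1
Why: Williamson ether synthesis in which K2CO3 ionises only the four phenols, so the secondary 3-OH stays free and no stereocentre is touched.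

**Step 2**
Reactants: 3 4-(benzyloxy)-2-hydroxybenzaldehyde; 4 1-[3,4-bis(benzyloxy)phenyl]ethanone
Product: 5 (E)-3-[4-(benzyloxy)-2-hydroxyphenyl]-1-[3,4-bis(benzyloxy)phenyl]prop-2-en-1-one
Conditions: KOH (aq), EtOH, rt; then AcOH to pH 6
Reagents that add atoms: none
Why: Claisen–Schmidt condensation of the enolate of 4 with the non-enolisable aldehyde 3, followed by E1cB loss of water, should give the thermodynamically favoured (E)-enone.

**Step 3**
Reactants: 2 5,7,3',4'-tetra-O-benzyl-(+)-catechin; 5 the 2-hydroxychalcone (2.5 equiv)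
Product: 8 (2R,3S)-5,7-bis(benzyloxy)-2-[3,4-bis(benzyloxy)phenyl]-6,8-bis{(4S)-7-(benzyloxy)-2-[3,4-bis(benzyloxy)phenyl]-4H-chromen-4-yl}chroman-3-ol, via flavylium ion pair 6 (not isolated), via C-8 mono-adduct 7 (not isolated)
Conditions: (R)-3,3'-bis(2,4,6-triisopropylphenyl)-1,1'-binaphthyl-2,2'-diyl N-triflylphosphoramide (15 mol%), 4 Å molecular sieves, toluene, 0 to 40 °C, argon
Reagents that add atoms: none
Why: The acid converts 5 (E-to-Z isomerisation of the O-protonated enone, attack of the phenol oxygen on the ketone carbon, loss of water to the sieves) into flavylium ion 6, the event that makes the ring-oxygen-to-C-2 bond of each fisetinidol ring C, and ring D of 2 then adds to C-4 of 6 within the ion pair, first at C-8 (giving 7) and then at C-6, each addition returning the proton to the catalyst. The closest known reaction type is the acid-mediated cyclodehydration of 2-hydroxychalcones to flavylium ions coupled with Friedel–Crafts addition of phloroglucinol ethers, naphthols or indoles at C-4 to give 2,4-diaryl-4H-chromenes, for which control by chiral phosphate-type counter-anions is known. Each pyran ring closes in the 6-exo-trig mode at the carbonyl carbon and is then aromatised to the pyrylium by dehydration. The two new C-4 stereocentres (both S) are set in the C–C bond-forming events by the chiral anion, which has to expose the Si face of C-4 of 6 twice; the catechin stereocentres are too remote to help or to hinder. The step needs C-alkylation only at C-8 and C-6 and ring closure only by the chalcone phenol, and both are secured by benzylation of every phenol of 2, which also keeps a ring D hydroxyl from adding to C-2 of the flav-2-ene to form a bridged ketal. Keeping the acid catalytic limits re-ionisation of 8 and hydride transfer from C-4 of the product to 6, and C-4 epimers, if formed, are diastereomers and separable.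

**Step 4**
Reactants: 8 the bis(4H-chromene)
Product: 10 deca-O-benzyl ether of the target, (2R,3S)-5,7-bis(benzyloxy)-2-[3,4-bis(benzyloxy)phenyl]-6,8-bis{(2R,3S,4S)-7-(benzyloxy)-2-[3,4-bis(benzyloxy)phenyl]-3-hydroxychroman-4-yl}chroman-3-ol, via tris(borane) adduct 9 (not isolated)
Conditions: BH3·SMe2 (excess), THF, 0 °C to rt; then NaOH (aq), H2O2, 0 °C to rt
Reagents that add atoms: hydrogen peroxide, OO
Why: Hydroboration–oxidation of the two enol ether double bonds places boron on C-3 and hydrogen on C-2 in a syn addition from the face opposite the pseudo-axial C-4 aryl group, and oxidation with retention should give 3-OH trans to the C-4 aryl and H-2 cis to 3-OH, which is the 2,3-trans-3,4-trans (2R,3S,4S) arrangement.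

**Step 5**
Reactants: 10 deca-O-benzyl ether of the target
Product: 11 fisetinidol-(4α→8)-catechin-(6→4α)-fisetinidol (target)
Conditions: H2 (1 atm), Pd(OH)2/C, THF/MeOH/H2O, rt
Reagents that add atoms: none
Why: Hydrogenolysis of the ten benzyl aryl ethers should leave the flavan C–O bonds, the interflavanyl C–C bonds and all stereocentres untouched under these mild conditions.

**Compound list**

1 | (+)-catechin, (2R,3S)-2-(3,4-dihydroxyphenyl)chromane-3,5,7-triol | O[C@H]1Cc2c(O)cc(O)cc2O[C@@H]1c1ccc(O)c(O)c1 | starting material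
2 | 5,7,3',4'-tetra-O-benzyl-(+)-catechin, (2R,3S)-5,7-bis(benzyloxy)-2-[3,4-bis(benzyloxy)phenyl]chroman-3-ol | O[C@H]1Cc2c(OCc3ccccc3)cc(OCc3ccccc3)cc2O[C@@H]1c1ccc(OCc2ccccc2)c(OCc2ccccc2)c1 | intermediate
3 | 4-(benzyloxy)-2-hydroxybenzaldehyde | O=Cc1ccc(OCc2ccccc2)cc1O | starting material
4 | 1-[3,4-bis(benzyloxy)phenyl]ethanone | CC(=O)c1ccc(OCc2ccccc2)c(OCc2ccccc2)c1 | starting material
5 | (E)-3-[4-(benzyloxy)-2-hydroxyphenyl]-1-[3,4-bis(benzyloxy)phenyl]prop-2-en-1-one | O=C(/C=C/c1ccc(OCc2ccccc2)cc1O)c1ccc(OCc2ccccc2)c(OCc2ccccc2)c1 | intermediate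
6 | 7-(benzyloxy)-2-[3,4-bis(benzyloxy)phenyl]chromenylium (flavylium) ion, paired with the chiral phosphoramidate anion, not isolated | c1ccccc1COc1ccc2ccc(-c3ccc(OCc4ccccc4)c(OCc4ccccc4)c3)[o+]c2c1 | intermediate
7 | (2R,3S)-5,7-bis(benzyloxy)-2-[3,4-bis(benzyloxy)phenyl]-8-{(4S)-7-(benzyloxy)-2-[3,4-bis(benzyloxy)phenyl]-4H-chromen-4-yl}chroman-3-ol, not isolated | c1c(OCc3ccccc3)c2c(c([C@@H]3c4ccc(OCc5ccccc5)cc4OC(c4ccc(OCc5ccccc5)c(OCc5ccccc5)c4)=C3)c1OCc1ccccc1)O[C@H](c1ccc(OCc3ccccc3)c(OCc3ccccc3)c1)[C@@H](O)C2 | intermediate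
8 | (2R,3S)-5,7-bis(benzyloxy)-2-[3,4-bis(benzyloxy)phenyl]-6,8-bis{(4S)-7-(benzyloxy)-2-[3,4-bis(benzyloxy)phenyl]-4H-chromen-4-yl}chroman-3-ol | c1ccccc1COc1ccc2c(c1)OC(c1ccc(OCc3ccccc3)c(OCc3ccccc3)c1)=C[C@@H]2c1c(OCc3ccccc3)c2c(c([C@@H]3c4ccc(OCc5ccccc5)cc4OC(c4ccc(OCc5ccccc5)c(OCc5ccccc5)c4)=C3)c1OCc1ccccc1)O[C@H](c1ccc(OCc3ccccc3)c(OCc3ccccc3)c1)[C@@H](O)C2 | intermediate
9 | tris(borane) adduct of 8, drawn at the monoalkylborane stage: BH2 on C-3 of both upper units (trans to the C-4 aryl, cis to H-2) and O-BH2 on the catechin 3-oxygen, not isolated | c1ccccc1COc1ccc2c(c1)O[C@H](c1ccc(OCc3ccccc3)c(OCc3ccccc3)c1)[C@@H](B)[C@@H]2c1c(OCc3ccccc3)c2c(c([C@@H]3c4ccc(OCc5ccccc5)cc4O[C@H](c4ccc(OCc5ccccc5)c(OCc5ccccc5)c4)[C@H]3B)c1OCc1ccccc1)O[C@H](c1ccc(OCc3ccccc3)c(OCc3ccccc3)c1)[C@@H](OB)C2 | intermediate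
10 | (2R,3S)-5,7-bis(benzyloxy)-2-[3,4-bis(benzyloxy)phenyl]-6,8-bis{(2R,3S,4S)-7-(benzyloxy)-2-[3,4-bis(benzyloxy)phenyl]-3-hydroxychroman-4-yl}chroman-3-ol | c1ccccc1COc1ccc2c(c1)O[C@H](c1ccc(OCc3ccccc3)c(OCc3ccccc3)c1)[C@@H](O)[C@@H]2c1c(OCc3ccccc3)c2c(c([C@@H]3c4ccc(OCc5ccccc5)cc4O[C@H](c4ccc(OCc5ccccc5)c(OCc5ccccc5)c4)[C@H]3O)c1OCc1ccccc1)O[C@H](c1ccc(OCc3ccccc3)c(OCc3ccccc3)c1)[C@@H](O)C2 | intermediate
11 | fisetinidol-(4α→8)-catechin-(6→4α)-fisetinidol, (2R,3S)-2-(3,4-dihydroxyphenyl)-6,8-bis[(2R,3S,4S)-2-(3,4-dihydroxyphenyl)-3,7-dihydroxychroman-4-yl]chromane-3,5,7-triol | Oc1ccc2c(c1)O[C@H](c1ccc(O)c(O)c1)[C@@H](O)[C@@H]2c1c(O)c2c(c([C@@H]3c4ccc(O)cc4O[C@H](c4ccc(O)c(O)c4)[C@H]3O)c1O)O[C@H](c1ccc(O)c(O)c1)[C@@H](O)C2 | target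

**Step count.** Total: 5 steps. Longest linear sequence: 4 steps (1 → 2 → 8 → 10 → 11).

**Steps most likely to fail**

1. Step 3. The process at risk is twofold: weak facial discrimination at C-4 of the flavylium ion in one or both additions, and stalling after the first addition because C-6 is flanked by two benzyloxy groups and the weak catalytic acid supplies only a low concentration of cation. The fallback sets out from 5 (with 2) and comes back at 8. The cation is made first and in stoichiometric amount: 5 with HBF4 (48% in water) in AcOH at rt should cyclise and dehydrate to 7-(benzyloxy)-2-[3,4-bis(benzyloxy)phenyl]chromenylium tetrafluoroborate F1, precipitated with Et2O. The ring-oxygen-to-C-2 bond is then closed in this separate operation. The solid salt F1 (2.4 equiv, in portions) is combined with 2 under chiral-anion phase-transfer conditions, (R)-3,3'-bis(2,4,6-triisopropylphenyl)-1,1'-binaphthyl-2,2'-diyl hydrogen phosphate (10 mol%), solid Na2CO3, toluene, rt. Only the ion pair with the chiral phosphate should dissolve, and Friedel–Crafts addition at C-8 and C-6 should give 8. Diastereomers at C-4 would be separated at 8 or at 10.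

2. Step 4. The process at risk is borane delivery to the face syn to the C-4 aryl group at the very hindered enol ethers, or β-elimination of the alkoxyborane with opening of the pyran ring. The fallback sets out from 8 and comes back at 10. Epoxidation with dimethyldioxirane in acetone/CH2Cl2/MeOH at −40 °C should occur anti to the C-4 aryl group, and methanol should open each epoxide at C-2 in situ to give the bis(2-methoxyflavan-3-ol) ketal F2. Ionic reduction of the bis(2-methoxyflavan-3-ol) ketal F2 with Et3SiH and catalytic TMSOTf in CH2Cl2 at −78 °C should proceed through the C-2 oxocarbenium ions with pseudo-axial hydride delivery. This places ring B equatorial, trans to 3-OH, as in the reduction of aryl C-glycoside ketals, and gives 10.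

3. Step 2. The process at risk is a sluggish condensation, because the aldehyde is deactivated as its phenoxide under base, with self-condensation of 4 taking over. The fallback sets out from 4 (with 3) and comes back at 5 by a Wittig olefination. α-Bromination of 4 with CuBr2 in EtOAc/CHCl3 at reflux should give 2-bromo-1-[3,4-bis(benzyloxy)phenyl]ethanone F3. PPh3 in toluene should give {2-[3,4-bis(benzyloxy)phenyl]-2-oxoethyl}triphenylphosphonium bromide F4, and NaOH (aq)/CH2Cl2 the stabilised ylide 1-[3,4-bis(benzyloxy)phenyl]-2-(triphenylphosphoranylidene)ethanone F5. Heating F5 with 3 in toluene should give the (E)-enone 5, since stabilised keto-ylides tolerate the free phenol.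

**Further compounds**

F1 | step 3 | 7-(benzyloxy)-2-[3,4-bis(benzyloxy)phenyl]chromenylium tetrafluoroborate | c1ccccc1COc1ccc2ccc(-c3ccc(OCc4ccccc4)c(OCc4ccccc4)c3)[o+]c2c1.F[B-](F)(F)F
F2 | step 4 | bis(2-methoxyflavan-3-ol) ketal: 10 in which C-2 of each upper unit carries OMe (cis to the C-4 aryl, trans to 3-OH) and ring B (cis to 3-OH) | c1ccccc1COc1ccc2c(c1)O[C@@](OC)(c1ccc(OCc3ccccc3)c(OCc3ccccc3)c1)[C@@H](O)[C@@H]2c1c(OCc3ccccc3)c2c(c([C@@H]3c4ccc(OCc5ccccc5)cc4O[C@@](OC)(c4ccc(OCc5ccccc5)c(OCc5ccccc5)c4)[C@H]3O)c1OCc1ccccc1)O[C@H](c1ccc(OCc3ccccc3)c(OCc3ccccc3)c1)[C@@H](O)C2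
F3 | step 2 | 2-bromo-1-[3,4-bis(benzyloxy)phenyl]ethanone | BrCC(=O)c1ccc(OCc2ccccc2)c(OCc2ccccc2)c1
F4 | step 2 | {2-[3,4-bis(benzyloxy)phenyl]-2-oxoethyl}triphenylphosphonium bromide | [Br-].O=C(C[P+](c1ccccc1)(c1ccccc1)c1ccccc1)c1ccc(OCc2ccccc2)c(OCc2ccccc2)c1
F5 | step 2 | 1-[3,4-bis(benzyloxy)phenyl]-2-(triphenylphosphoranylidene)ethanone | O=C(C=P(c1ccccc1)(c1ccccc1)c1ccccc1)c1ccc(OCc2ccccc2)c(OCc2ccccc2)c1
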